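**Assumption:** the SMILES is taken at face value: 3R,6R,7S,8R,10R, 1E, 4Z, (Z)-angelate, H-6 and H-7 cis on the lactone. Position labels use germacrane numbering (C3 acetate carbon, C6 lactone carbinol, C7 ring-fusion carbon, C8 angelate carbon, C10 tertiary carbinol, C11=C13 methylene, C12 lactone carbonyl).

## Retrosynthetic overview

1. Target ⇐ angeloylation of the C8 hydroxyl of the 8,10-diol lactone ⇐ removal of two silyl ethers.
2. Both rings in one operation: the C6–C7 bond is closed by reductive metalation of a (2Z)-2-(bromomethyl)enoate, so that C7 (the acrylate β-carbon) attacks the C6 enal carbon as an α-methylene ester homoenolate equivalent. The ten-membered carbocycle forms first, then the γ-lactone (O6 onto C12) in the same flask; C6 and C7 are set here.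
3. Open chain C13…C6 ⇐ catalyst-controlled alkenylzinc addition (C2–C3 bond, sets C3 and the 1E olefin) of a hydroborated alkyne to a (Z)-enal.
4. Alkyne half ⇐ Morita–Baylis–Hillman reaction (C7–C11) ⇐ chelation-controlled ethynylation (C10) ⇐ proline aldol of acetone with dimethoxyacetaldehyde (C8).
5. (Z)-Enal half (C3–C6, C15) ⇐ Still–Gennari olefination of the same dimethoxyacetaldehyde.

## Route

Step 1
Reactants: 1 acetone; 2 2,2-dimethoxyacetaldehyde
Product: 3 (R)-4-hydroxy-5,5-dimethoxypentan-2-one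
Conditions: L-proline (30 mol%), acetone/DMSO 1:4, rt, 48 h
Reagents that add atoms: none
Why: List–Barbas proline-catalysed direct aldol, in which the acetone enamine adds to the Re face of the non-enolisable aldehyde through the carboxylic-acid-organised transition state, setting the carbinol centre (future C8) as R.

Step 2
Reactants: 3 (R)-4-hydroxy-5,5-dimethoxypentan-2-one; 4 ethynylmagnesium bromide
Product: 5 (3R,5R)-6,6-dimethoxy-3-methylhex-1-yne-3,5-diol
Conditions: 4 (3.5 equiv), THF, −78 → −20 °C; H2O (pH 7)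
Reagents that add atoms: none
Why: Chelation-controlled (Cram-chelate, 1,3-induction) Grignard addition, in which the magnesium alkoxide of the β-hydroxy ketone forms a six-membered chelate with the carbinol substituent equatorial and the small ethynyl group attacks axially, trans to that substituent, giving the 1,3-anti diol with the new tertiary centre (future C10) R; the minor syn isomer is removed by chromatography.

Step 3
Reactants: 5 (3R,5R)-6,6-dimethoxy-3-methylhex-1-yne-3,5-diol
Product: 8 (2R,4R)-4-methyl-2,4-bis(triethylsilyloxy)hex-5-ynal, via bis-TES acetal 6 (not isolated), via lutidinium salt 7 (not isolated)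
Conditions: Et3SiOTf (4.5 equiv), 2,6-lutidine (6 equiv), CH2Cl2, −40 → 0 °C; then H2O, rt
Reagents that add atoms: triethylsilyl triflate, CC[Si](CC)(CC)OS(=O)(=O)C(F)(F)F; water, O
Why: Silyl triflate/2,6-lutidine silylates the secondary and the tertiary hydroxyl and in the same medium converts the dimethyl acetal into a pyridinium N,O-acetal that is hydrolysed on aqueous work-up (Fujioka-type acetal cleavage), so the aldehyde is released without acid and the α-silyloxy centre is not epimerised; no new stereocentre.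

Step 4
Reactants: 8 (2R,4R)-4-methyl-2,4-bis(triethylsilyloxy)hex-5-ynal; 9 methyl acrylate
Product: 10 methyl (4R,6R)-3-hydroxy-6-methyl-2-methylidene-4,6-bis(triethylsilyloxy)oct-7-ynoate (C3 epimers)
Conditions: DABCO (1 equiv), 9 (10 equiv, neat), rt, 4 d
Reagents that add atoms: none
Why: Morita–Baylis–Hillman reaction of the reactive α-silyloxy aldehyde with the DABCO–acrylate zwitterion; the new carbinol centre is formed as an epimer mixture, which is inconsequential because it becomes sp2 in step 11.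

Step 5
Reactants: 10 methyl (4R,6R)-3-hydroxy-6-methyl-2-methylidene-4,6-bis(triethylsilyloxy)oct-7-ynoate
Product: 11 methyl (4R,6R)-3-acetoxy-6-methyl-2-methylidene-4,6-bis(triethylsilyloxy)oct-7-ynoate (C3 epimers)
Conditions: Ac2O, Et3N, DMAP (5 mol%), CH2Cl2, 0 °C
Reagents that add atoms: acetic anhydride, CC(=O)OC(C)=O
Why: DMAP-catalysed acetylation turns the allylic alcohol into the leaving group for the later SN2' step and masks it during the organozinc chemistry; no stereocentre is touched.

Step 6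
Reactants: 2 2,2-dimethoxyacetaldehyde; 12 methyl 2-[bis(2,2,2-trifluoroethoxy)phosphoryl]propanoate
Product: 13 methyl (Z)-4,4-dimethoxy-2-methylbut-2-enoate
Conditions: KN(SiMe3)2, 18-crown-6, THF, −78 °C
Reagents that add atoms: none
Why: Still–Gennari variant of the Horner–Wadsworth–Emmons olefination, in which the bis(trifluoroethyl) phosphonate eliminates under kinetic control to the (Z)-trisubstituted enoate (the future 4Z olefin with C3 and C6 cis).

Step 7
Reactants: 13 methyl (Z)-4,4-dimethoxy-2-methylbut-2-enoate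
Product: 14 (Z)-4,4-dimethoxy-2-methylbut-2-en-1-ol
Conditions: i-Bu2AlH (2.2 equiv), CH2Cl2, −78 °C; aq. KNaC4H4O6
Reagents that add atoms: none
Why: 1,2-Reduction of the enoate by the aluminium hydride at low temperature gives the allylic alcohol without touching the acetal or the olefin geometry (non-acidic tartrate work-up).

Step 8
Reactants: 14 (Z)-4,4-dimethoxy-2-methylbut-2-en-1-ol
Product: 15 (Z)-4,4-dimethoxy-2-methylbut-2-enal
Conditions: MnO2 (15 equiv), CH2Cl2, rt
Reagents that add atoms: none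
Why: Chemoselective allylic oxidation with MnO2 under neutral heterogeneous conditions, which keeps the (Z)-enal from isomerising.

Step 9
Reactants: 11 methyl (4R,6R)-3-acetoxy-6-methyl-2-methylidene-4,6-bis(triethylsilyloxy)oct-7-ynoate; 15 (Z)-4,4-dimethoxy-2-methylbut-2-enal
Product: 19 methyl (4R,6R,7E,9R,10Z)-3,9-diacetoxy-12,12-dimethoxy-6,10-dimethyl-2-methylidene-4,6-bis(triethylsilyloxy)dodeca-7,10-dienoate, via alkenylborane 16 (not isolated), via alkenylzinc 17 (not isolated), via zinc alkoxide 18 (not isolated)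
Conditions: (c-C6H11)2BH (1.05 equiv), toluene, 0 °C → rt; Me2Zn, −78 °C; (+)-MIB [(2R)-3-exo-morpholinoisoborneol] (5 mol%), 15, −20 → 0 °C; then Ac2O, rt
Reagents that add atoms: acetic anhydride, CC(=O)OC(C)=O
Why: Oppolzer-type hydroboration / boron-to-zinc exchange / amino-alcohol-catalysed alkenylzinc addition, in which syn-hydroboration fixes the 1E olefin and the chiral zinc aminoalkoxide delivers the alkenyl group to the Re face of the enal (the mirror image of the Si-selective (−)-MIB system), setting the carbinol centre (future C3) as R; the zinc alkoxide is acetylated in the same flask.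

Step 10
Reactants: 19 methyl (4R,6R,7E,9R,10Z)-3,9-diacetoxy-12,12-dimethoxy-6,10-dimethyl-2-methylidene-4,6-bis(triethylsilyloxy)dodeca-7,10-dienoate
Product: 20 methyl (4R,6R,7E,9R,10Z)-3,9-diacetoxy-6,10-dimethyl-2-methylidene-12-oxo-4,6-bis(triethylsilyloxy)dodeca-7,10-dienoate
Conditions: (CO2H)2 (10% aq.) on SiO2, CH2Cl2, 0 °C → rt
Reagents that add atoms: water, O
Why: Mild acid hydrolysis of an allylic (vinylogous) dimethyl acetal, which ionises far more easily than any other group present, so the (Z)-enal is unmasked while the silyl ethers and both acetates survive.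

Step 11
Reactants: 20 methyl (4R,6R,7E,9R,10Z)-3,9-diacetoxy-6,10-dimethyl-2-methylidene-12-oxo-4,6-bis(triethylsilyloxy)dodeca-7,10-dienoate
Product: 21 methyl (2Z,4R,6R,7E,9R,10Z)-9-acetoxy-2-(bromomethyl)-6,10-dimethyl-12-oxo-4,6-bis(triethylsilyloxy)dodeca-2,7,10-trienoate
Conditions: LiBr (5 equiv), THF, rt; used crude
Reagents that add atoms: lithium bromide, [Li+].[Br-]
Why: SN2' substitution (conjugate addition of bromide, elimination of acetate) on the Morita–Baylis–Hillman acetate gives the thermodynamically preferred trisubstituted allyl bromide with the ester trans to the chain (2Z); the bis-allylic C9 acetate is not an SN2' acceptor and stays.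

Step 12
Reactants: 21 methyl (2Z,4R,6R,7E,9R,10Z)-9-acetoxy-2-(bromomethyl)-6,10-dimethyl-12-oxo-4,6-bis(triethylsilyloxy)dodeca-2,7,10-trienoate
Product: 24 (3R,6R,7R,8R,10R,1E,4Z)-3-acetoxy-8,10-bis(triethylsilyloxy)germacra-1,4,11(13)-trien-12,6-olide, via allylchromium species 22 (not isolated), via chromium alkoxide 23 (not isolated)
Conditions: CrCl2 (8 equiv), THF, 0.002 M (syringe pump, 12 h), rt; then 40 °C, 2 h; H2O
Reagents that add atoms: none
Why: Intramolecular Nozaki–Hiyama (Barbier-type) allylation used as a polarity-reversed ring closure, in which two-electron reduction of the allylic bromide by divalent chromium makes C7 (the natively electrophilic β-carbon of the acrylate) a nucleophile, an α-methylene ester homoenolate equivalent, that attacks the equally electrophilic C6 carbonyl carbon; the (Z)-allylchromium reacts through a chair (Zimmerman–Traxler) transition state with the C8 chain axial and the enal residue equatorial (syn adduct, hence the cis-fused lactone), C8 directs the face of C7 (H-8 in the allyl plane to avoid 1,3-allylic strain, the tether carbon C9 on the attacked face, the bulky silyloxy group turned outward), and the chromium alkoxide then lactonises onto the methyl ester, giving the C6/C7 configuration of the target (the C7 descriptor reads R here only because of the silyl group).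

Step 13
Reactants: 24 (3R,6R,7R,8R,10R,1E,4Z)-3-acetoxy-8,10-bis(triethylsilyloxy)germacra-1,4,11(13)-trien-12,6-olide
Product: 25 (3R,6R,7S,8R,10R,1E,4Z)-3-acetoxy-8,10-dihydroxygermacra-1,4,11(13)-trien-12,6-olide
Conditions: HF·pyridine, pyridine, THF, 0 °C → rt
Reagents that add atoms: none
Why: Fluoride-driven Si–O cleavage with pyridine-buffered HF·pyridine removes both triethylsilyl ethers without harming the bis-allylic acetate or the α-methylene lactone.

Step 14
Reactants: 25 (3R,6R,7S,8R,10R,1E,4Z)-3-acetoxy-8,10-dihydroxygermacra-1,4,11(13)-trien-12,6-olide; 26 angelic acid [(Z)-2-methylbut-2-enoic acid]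
Product: 28 CNP0181631.1, (3R,6R,7S,8R,10R,1E,4Z)-3-acetoxy-8-angeloyloxy-10-hydroxygermacra-1,4,11(13)-trien-12,6-olide, via mixed anhydride 27 (not isolated)
Conditions: 2,4,6-Cl3C6H2COCl, Et3N, toluene, rt; then 25, 75 °C
Reagents that add atoms: none
Why: Yamaguchi-type esterification through the angelic 2,4,6-trichlorobenzoic anhydride acylates only the secondary C8 hydroxyl (the tertiary C10 hydroxyl is inert), and the DMAP-free protocol avoids addition–elimination isomerisation of the (Z)-angelate to the tiglate.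

## Compound list

1 | acetone | CC(C)=O | starting material
2 | 2,2-dimethoxyacetaldehyde | COC(OC)C=O | starting material
3 | (R)-4-hydroxy-5,5-dimethoxypentan-2-one | CC(=O)C[C@@H](O)C(OC)OC | intermediate
4 | ethynylmagnesium bromide | C#C[Mg]Br | starting material
5 | (3R,5R)-6,6-dimethoxy-3-methylhex-1-yne-3,5-diol | C#C[C@](C)(O)C[C@@H](O)C(OC)OC | intermediate
6 | (3R,5R)-6,6-dimethoxy-3-methyl-3,5-bis(triethylsilyloxy)hex-1-yne | C#C[C@](C)(O[Si](CC)(CC)CC)C[C@@H](O[Si](CC)(CC)CC)C(OC)OC | intermediate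
7 | 1-[(2R,4R)-1-methoxy-4-methyl-2,4-bis(triethylsilyloxy)hex-5-yn-1-yl]-2,6-dimethylpyridinium triflate (C1 epimers) | C#C[C@](C)(O[Si](CC)(CC)CC)C[C@@H](O[Si](CC)(CC)CC)C(OC)[n+]1c(C)cccc1C.[O-]S(=O)(=O)C(F)(F)F | intermediate
8 | (2R,4R)-4-methyl-2,4-bis(triethylsilyloxy)hex-5-ynal | C#C[C@](C)(O[Si](CC)(CC)CC)C[C@@H](O[Si](CC)(CC)CC)C=O | intermediate
9 | methyl acrylate | C=CC(=O)OC | starting material
10 | methyl (4R,6R)-3-hydroxy-6-methyl-2-methylidene-4,6-bis(triethylsilyloxy)oct-7-ynoate (C3 epimers) | C#C[C@](C)(O[Si](CC)(CC)CC)C[C@@H](O[Si](CC)(CC)CC)C(O)C(=C)C(=O)OC | intermediate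
11 | methyl (4R,6R)-3-acetoxy-6-methyl-2-methylidene-4,6-bis(triethylsilyloxy)oct-7-ynoate (C3 epimers) | C#C[C@](C)(O[Si](CC)(CC)CC)C[C@@H](O[Si](CC)(CC)CC)C(OC(C)=O)C(=C)C(=O)OC | intermediate
12 | methyl 2-[bis(2,2,2-trifluoroethoxy)phosphoryl]propanoate | COC(=O)C(C)P(=O)(OCC(F)(F)F)OCC(F)(F)F | starting material
13 | methyl (Z)-4,4-dimethoxy-2-methylbut-2-enoate | COC(=O)/C(C)=C\C(OC)OC | intermediate
14 | (Z)-4,4-dimethoxy-2-methylbut-2-en-1-ol | OC/C(C)=C\C(OC)OC | intermediate
15 | (Z)-4,4-dimethoxy-2-methylbut-2-enal | O=C/C(C)=C\C(OC)OC | intermediate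
16 | methyl (4R,6R,7E)-3-acetoxy-8-(dicyclohexylboranyl)-6-methyl-2-methylidene-4,6-bis(triethylsilyloxy)oct-7-enoate | C1CCCCC1B(C2CCCCC2)/C=C/[C@](C)(O[Si](CC)(CC)CC)C[C@@H](O[Si](CC)(CC)CC)C(OC(C)=O)C(=C)C(=O)OC | intermediate
17 | (E)-alkenyl(methyl)zinc corresponding to 16 (ZnMe in place of the boranyl group) | C[Zn]/C=C/[C@](C)(O[Si](CC)(CC)CC)C[C@@H](O[Si](CC)(CC)CC)C(OC(C)=O)C(=C)C(=O)OC | intermediate
18 | methylzinc (9R)-alkoxide of the coupled chain (O–ZnMe in place of the C9 acetate of 19) | COC(OC)/C=C(/C)[C@H](O[Zn]C)/C=C/[C@](C)(O[Si](CC)(CC)CC)C[C@@H](O[Si](CC)(CC)CC)C(OC(C)=O)C(=C)C(=O)OC | intermediate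
19 | methyl (4R,6R,7E,9R,10Z)-3,9-diacetoxy-12,12-dimethoxy-6,10-dimethyl-2-methylidene-4,6-bis(triethylsilyloxy)dodeca-7,10-dienoate (C3 epimers) | COC(OC)/C=C(/C)[C@H](OC(C)=O)/C=C/[C@](C)(O[Si](CC)(CC)CC)C[C@@H](O[Si](CC)(CC)CC)C(OC(C)=O)C(=C)C(=O)OC | intermediate
20 | methyl (4R,6R,7E,9R,10Z)-3,9-diacetoxy-6,10-dimethyl-2-methylidene-12-oxo-4,6-bis(triethylsilyloxy)dodeca-7,10-dienoate (C3 epimers) | O=C/C=C(/C)[C@H](OC(C)=O)/C=C/[C@](C)(O[Si](CC)(CC)CC)C[C@@H](O[Si](CC)(CC)CC)C(OC(C)=O)C(=C)C(=O)OC | intermediate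
21 | methyl (2Z,4R,6R,7E,9R,10Z)-9-acetoxy-2-(bromomethyl)-6,10-dimethyl-12-oxo-4,6-bis(triethylsilyloxy)dodeca-2,7,10-trienoate | O=C/C=C(/C)[C@H](OC(C)=O)/C=C/[C@](C)(O[Si](CC)(CC)CC)C[C@@H](O[Si](CC)(CC)CC)/C=C(\CBr)C(=O)OC | intermediate
22 | allylchromium dichloride from 21 (CH2–CrCl2 in place of CH2Br, trivalent chromium) | O=C/C=C(/C)[C@H](OC(C)=O)/C=C/[C@](C)(O[Si](CC)(CC)CC)C[C@@H](O[Si](CC)(CC)CC)/C=C(\C[Cr](Cl)Cl)C(=O)OC | intermediate
23 | methyl 2-[(3Z,6E)-5-acetoxy-2-(dichlorochromiooxy)-4,8-dimethyl-8,10-bis(triethylsilyloxy)cyclodeca-3,6-dien-1-yl]prop-2-enoate, configured as in 24 | COC(=O)C(=C)[C@@H]1[C@H](O[Cr](Cl)Cl)/C=C(/C)[C@H](OC(C)=O)/C=C/[C@](C)(O[Si](CC)(CC)CC)C[C@H]1O[Si](CC)(CC)CC | intermediate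
24 | (3R,6R,7R,8R,10R,1E,4Z)-3-acetoxy-8,10-bis(triethylsilyloxy)germacra-1,4,11(13)-trien-12,6-olide | C=C1C(=O)O[C@@H]2/C=C(/C)[C@H](OC(C)=O)/C=C/[C@](C)(O[Si](CC)(CC)CC)C[C@@H](O[Si](CC)(CC)CC)[C@H]12 | intermediate
25 | (3R,6R,7S,8R,10R,1E,4Z)-3-acetoxy-8,10-dihydroxygermacra-1,4,11(13)-trien-12,6-olide | C=C1C(=O)O[C@@H]2/C=C(/C)[C@H](OC(C)=O)/C=C/[C@](C)(O)C[C@@H](O)[C@H]12 | intermediate
26 | angelic acid, (Z)-2-methylbut-2-enoic acid | C/C=C(/C)C(=O)O | starting material
27 | (Z)-2-methylbut-2-enoic 2,4,6-trichlorobenzoic anhydride | C/C=C(/C)C(=O)OC(=O)c1c(Cl)cc(Cl)cc1Cl | intermediate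
28 | CNP0181631.1, (3R,6R,7S,8R,10R,1E,4Z)-3-acetoxy-8-[(Z)-2-methylbut-2-enoyloxy]-10-hydroxygermacra-1,4,11(13)-trien-12,6-olide | C=C1C(=O)O[C@@H]2/C=C(/C)[C@H](OC(C)=O)/C=C/[C@](C)(O)C[C@@H](OC(=O)/C(C)=C\C)[C@H]12 | target

## Step count and risks

Total steps: 14. Longest linear sequence: 11 steps (steps 1–5, then 9–14); the enal branch (steps 6–8) is 3 steps.

**Step 12 (most likely to fail).** The ring closure must beat oligomerisation, and the C6/C7 configuration rests on a transition-state model, not on a direct precedent for this substitution pattern. Fallback: set out from 19 and make the nucleophile an isolable allylboronate instead of a transient organochromium. Copper-catalysed SN2' borylation of the Morita–Baylis–Hillman acetate (B2pin2, CuCl, PCy3, KOAc, THF) gives the allylboronate acetal F1. The same wet-silica/oxalic acid hydrolysis as in step 10 gives the allylboronate enal F2. Slow addition of F2 to Sc(OTf)3 (10 mol%) in CH2Cl2 at −40 → 0 °C (or plain toluene at 80 °C) closes the ring by intramolecular allylboration through a closed chair with retention of the boronate geometry. The resulting borate lactonises, and the route is rejoined at 24.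

**Step 9.** The alkenylzinc carries an ester, an allylic acetate and a quaternary allylic centre, and the enal is (Z)-configured; conversion or facial selectivity may suffer. Fallback: set out from 11 and 15 and use an alkynyl instead of an alkenyl nucleophile. Zinc alkynylide addition (Me2Zn, the ProPhenol enantiomer that delivers the alkynyl group to the Re face, toluene, 0 °C) gives the propargylic alcohol F3. trans-Selective semi-hydrogenation ([Cp*RuCl(cod)], H2, CH2Cl2) gives the (E)-bis-allylic alcohol F4. Ac2O/Et3N/DMAP then rejoins the route at 19.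

**Step 2.** The 1,3-induction on a methyl ketone may be weak or may run in the syn sense. Fallback: set out from 1 and 2 and let C10 control C8 instead of the reverse. D-Proline gives the (S)-ketol F5. The same ethynylation, now syn-selective, gives the syn diol F6, in which the tertiary centre already has the required R configuration. Dess–Martin oxidation of the secondary alcohol gives the β-hydroxy ketone F7. Chelation-controlled reduction (Et2BOMe, NaBH4, THF/MeOH, −78 °C) then delivers hydride cis to the small ethynyl group, which sits axial in the boron chelate while methyl is equatorial, and rejoins the route at 5.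

## Further compounds

F1 | step 12 | methyl (2E,4R,6R,7E,9R,10Z)-9-acetoxy-12,12-dimethoxy-6,10-dimethyl-2-[(4,4,5,5-tetramethyl-1,3,2-dioxaborolan-2-yl)methyl]-4,6-bis(triethylsilyloxy)dodeca-2,7,10-trienoate | COC(OC)/C=C(/C)[C@H](OC(C)=O)/C=C/[C@](C)(O[Si](CC)(CC)CC)C[C@@H](O[Si](CC)(CC)CC)/C=C(\CB1OC(C)(C)C(C)(C)O1)C(=O)OC
F2 | step 12 | methyl (2E,4R,6R,7E,9R,10Z)-9-acetoxy-6,10-dimethyl-12-oxo-2-[(4,4,5,5-tetramethyl-1,3,2-dioxaborolan-2-yl)methyl]-4,6-bis(triethylsilyloxy)dodeca-2,7,10-trienoate | O=C/C=C(/C)[C@H](OC(C)=O)/C=C/[C@](C)(O[Si](CC)(CC)CC)C[C@@H](O[Si](CC)(CC)CC)/C=C(\CB1OC(C)(C)C(C)(C)O1)C(=O)OC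
F3 | step 9 | methyl (4R,6R,9S,10Z)-3-acetoxy-9-hydroxy-12,12-dimethoxy-6,10-dimethyl-2-methylidene-4,6-bis(triethylsilyloxy)dodec-10-en-7-ynoate (C3 epimers) | COC(OC)/C=C(/C)[C@H](O)C#C[C@](C)(O[Si](CC)(CC)CC)C[C@@H](O[Si](CC)(CC)CC)C(OC(C)=O)C(=C)C(=O)OC
F4 | step 9 | methyl (4R,6R,7E,9R,10Z)-3-acetoxy-9-hydroxy-12,12-dimethoxy-6,10-dimethyl-2-methylidene-4,6-bis(triethylsilyloxy)dodeca-7,10-dienoate (C3 epimers) | COC(OC)/C=C(/C)[C@H](O)/C=C/[C@](C)(O[Si](CC)(CC)CC)C[C@@H](O[Si](CC)(CC)CC)C(OC(C)=O)C(=C)C(=O)OC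
F5 | step 2 | (S)-4-hydroxy-5,5-dimethoxypentan-2-one | CC(=O)C[C@H](O)C(OC)OC
F6 | step 2 | (3R,5S)-6,6-dimethoxy-3-methylhex-1-yne-3,5-diol | C#C[C@](C)(O)C[C@H](O)C(OC)OC
F7 | step 2 | (R)-4-hydroxy-1,1-dimethoxy-4-methylhex-5-yn-2-one | C#C[C@](C)(O)CC(=O)C(OC)OC
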